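## Structural features

The target is an achiral, pentabrominated diphenyl ether: two benzene rings joined only by one oxygen between C6 of ring A and C1' of ring B, with no stereocentre anywhere. Ring A is an anisole (C1 OMe) with bromine at C2 and C4 and the bridging oxygen at C6; ring B carries the bridging oxygen at C1', bromine at C2', C4' and C5', hydrogen at C3' and a free hydroxyl at C6'. Each ring therefore has a catechol-type 1,2-dioxygen pattern, and the two non-bridging oxygens must be told apart, one as a methyl ether and one as a free phenol. The fragile elements are the five aryl C–Br bonds, which rule out unselective halogen–metal exchange, reducing conditions and most transition-metal couplings, and the acidic polybromophenol. The real difficulty is twofold: the ether links a weakly nucleophilic, doubly ortho-flanked oxygen to a ring with no activating group for substitution, and the ring B bromines sit ortho and meta to the C6' hydroxyl with the para position (C3') empty, a pattern that hydroxyl-directed bromination of a preformed diaryl ether cannot deliver. Every halogen is therefore best installed on simple monocyclic precursors before the rings are joined. The key step uses the sequence C2(Br)–C1(O)–C6(O) of ring A: two adjacent oxygen-bearing carbons next to a C–Br bond are the two carbons of 3,5-dibromobenzyne, whose bromine decides that C6 receives the nucleophilic oxygen and C1 the electrophilic one.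

## Logic of the disconnections

15 to 13 (through 14). The C6'–O bond of the free hydroxyl on ring B is traced back to a C6'–CHO bond. The reason is that ring B must enter the ether-forming step with one phenolic oxygen only, and a formyl group is a carbon mask for the second oxygen that cannot compete as a nucleophile. The gain is that the differentiation of the two ring B oxygens disappears. The demand on the forward step is aryl rather than hydride migration in a peracid oxidation of an electron-poor aldehyde flanked on both sides.

13 to 12 to 11. The O–CH3 bond on C1 of ring A and the two C–O bonds of the acetal are cut. Methylation is placed where the ring A hydroxyl is the only free hydroxyl in the molecule, so no selectivity is needed. The acetal is kept until after the methylation only because it is already there. The forward steps demand nothing beyond base stability of the acetal and acid stability of the aryl ethers.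

11 to 3 and 6 (through 7, 8, 9 and 10). Both oxygen–carbon bonds of ring A, O–C6 (the ether) and C1–O (the hydroxyl), are cut in one operation. This turns ring A into aryne 8 and reduces the problem to two monocyclic arenes that already carry all five bromines. The forward step must generate 8 from 3 by exchange at iodine alone, with an exchange reagent that does not itself add to 8. It must then make the hindered aryloxide 7 add at C6, and keep the ortho-bromo aryl Grignard 9 intact until boron, and then oxygen, replaces magnesium at C1.

3 to 2 to 1. The O–S bond of the sulfonate and the C6–I bond are cut. The hydroxyl of 1 directs iodine to its only free ortho position, so the ortho relationship between leaving group and exchangeable halogen that 8 requires is obtained without any regiochemical choice. The only demand is monoiodination of a deactivated phenol.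

6 to 5 to 4. The acetal C–O bonds and the two C–Br bonds ortho and para to the hydroxyl of 5 are cut. The bromine that direct bromination cannot place (the one that ends at C5') is bought with 4, and the hydroxyl of 4 directs the other two to exactly the positions that become C2' and C4'. The forward steps need a clean double bromination and an acetalization that leaves the phenol free.

## Other disconnections considered

Alternative 1: Ring B is cut at C1'–C2' and C4'–C5' and built from an aryloxyacetone of ring A, 1-(3,5-dibromo-2-methoxyphenoxy)propan-2-one A1, and sodium nitromalonaldehyde A2. The forward key step is a double aldol condensation in aqueous NaOH that closes ring B as the nitrophenol A3.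
- The route would continue by nitro reduction, bromination at C2', C4' and C5', and diazotisation with reductive loss of nitrogen.
- In its favour: ring A arrives complete, so no hydroxyl differentiation is needed. No aryl–metal species is ever formed next to a C–Br bond. The ether-oxygen/hydroxyl relationship on ring B is fixed by the way the ring is assembled. The condensation of ketones with A2 to para-nitrophenols is an established reaction type. On precedent for the key step this alternative is the better one.
- Against it: A2 is an impact-sensitive energetic salt. The unsymmetrical ketone A1 must condense at both its methyl and its aryloxymethylene carbon. After A3 all three ring B bromines still have to be introduced, on an oxidation-prone para-aminophenol, and the nitrogen then has to be removed.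
- On step count the two plans are about equal, but this sequence is fully linear and places three halogens late, whereas the chosen plan is convergent and joins two finished rings.

Alternative 2: Ring A is cut at C2–C3 and C5–C6 and built from the aryloxyacetone of ring B, A4 (obtainable from 6 by O-alkylation), and bromomalonaldehyde A5. The forward key step is a base-mediated (3+3) double condensation giving the 4-bromophenol A6.
- Ortho bromination of A6 would then give 11, and the route would finish as in the chosen plan.
- In its favour: it shares 6 and the whole endgame. The C4 bromine comes with the three-carbon unit. The oxygen pattern of ring A follows from the ketone carbonyl and its α-carbon without regiochemical doubt, so on regiocontrol it is the equal of the chosen plan. No organometallic reagent is needed.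
- Against it: bromine does not activate the dialdehyde as nitro does, and A5 under base can lose bromide or self-condense. The tribromoaryloxide of A4 is a good leaving group β to the first aldol centre. The later bromination releases HBr in the presence of the acetal.
- The total is eight steps, as in the chosen plan, but all in one line against six in the longest line there.
- Neither key step has direct precedent. The chosen one is composed of individually known elementary events, which is the reason for preferring it.

Alternative 3: Ring A is traced back to a cyclohexanone. The ether bond is formed as an sp3 C–O bond by alkylating 5 with racemic 2-chlorocyclohexanone A7 to give the racemic aryloxy ketone A8. The forward key step treats A8 with excess Br2 in acetic acid, which should aromatise the ring and brominate C2 and C4 to give the hydroxy aldehyde A9.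
- Methylation of A9 gives 13, so the endgame is shared.
- In its favour: five steps in all against eight, no protecting group, no organometallic step and very cheap reagents. On step economy it is clearly the better plan. The hydroxyl formed in the pot directs bromine to its ortho and para positions, which is the target pattern, so the regiochemical logic is as sound as that of the aryne. The stereocentre of A8 is erased on aromatisation, so its racemic nature costs nothing.
- Against it: one flask must carry out two dehydrogenations and two brominations while releasing HBr. α-Bromination can occur at the carbon bearing the aryloxy group, where bromide can displace the weakly basic tribromoaryloxide and break the ether. A third bromine can enter ring A para to the ether oxygen. The free aldehyde is exposed to bromine. The alkylation giving A8 asks a hindered, weakly nucleophilic phenoxide to displace a secondary α-halide.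
- The chosen plan is longer but asks each step for one selectivity at a time and fixes every bromine before the rings are joined. The alternative is shorter but concentrates the risk in one multi-event operation.

Key step: step 5

Remark on the chemistry: the target has no stereocentre, so no SMILES on the route carries a stereodescriptor. Compounds 3, 6 and 11 map atom for atom onto rings A and B of the target. Ring atoms are numbered as in the first section.

## Route

Step 1
Reactants: 1 2,4-dibromophenol
Product: 2 2,4-dibromo-6-iodophenol
Conditions: NIS (1.05 equiv), TsOH·H2O (10 mol %), MeCN, rt
Reagents that add atoms: N-iodosuccinimide, O=C1CCC(=O)N1I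
Why: Electrophilic aromatic iodination; the hydroxyl activates only its one remaining ortho position, the para and the other ortho position being occupied by bromine, so a single regioisomer is expected.

Step 2
Reactants: 2 2,4-dibromo-6-iodophenol
Product: 3 2,4-dibromo-6-iodophenyl trifluoromethanesulfonate
Conditions: Tf2O, pyridine, CH2Cl2, 0 °C
Reagents that add atoms: trifluoromethanesulfonic anhydride, O=S(=O)(OS(=O)(=O)C(F)(F)F)C(F)(F)F
Why: O-Sulfonylation (triflation) of an acidic 2,6-dihalophenol with pyridine as base; no carbon centre is touched and the C–I bond ends ortho to the leaving group as the aryne requires.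

Step 3
Reactants: 4 2-bromo-6-hydroxybenzaldehyde
Product: 5 2,3,5-tribromo-6-hydroxybenzaldehyde
Conditions: Br2 (2.1 equiv), NaOAc, AcOH, rt
Reagents that add atoms: bromine, BrBr
Why: Electrophilic aromatic bromination; the hydroxyl directs to its free ortho and para positions, the meta-directing formyl group and the ring bromine point to the same two carbons, and NaOAc buffers the HBr. The bromine next to the formyl group, which no hydroxyl-directed bromination or ortho-formylation of a tribromophenol would place reliably, comes with the starting material.

Step 4
Reactants: 5 2,3,5-tribromo-6-hydroxybenzaldehyde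
Product: 6 3,4,6-tribromo-2-(1,3-dioxolan-2-yl)phenol
Conditions: ethylene glycol, TsOH·H2O (cat.), toluene, reflux, Dean–Stark
Reagents that add atoms: ethylene glycol, OCCO
Why: Acid-catalysed acetalization with azeotropic removal of water; the electron-poor carbonyl favours the acetal at equilibrium and the phenolic hydroxyl does not take part.

Step 5
Reactants: 6 3,4,6-tribromo-2-(1,3-dioxolan-2-yl)phenol; 3 2,4-dibromo-6-iodophenyl trifluoromethanesulfonate
Product: 11 2,4-dibromo-6-[3,4,6-tribromo-2-(1,3-dioxolan-2-yl)phenoxy]phenol, via chloromagnesium aryloxide 7 (not isolated), via 3,5-dibromobenzyne 8 (not isolated), via arylmagnesium chloride 9 (not isolated), via dimethyl arylboronate 10 (not isolated)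
Conditions: 6 (2 equiv), Me3SiCH2MgCl (2 equiv), THF, 0 °C; then 3 (1 equiv), −78 °C, Me3SiCH2MgCl (1.2 equiv) added slowly; B(OMe)3 (4 equiv), −78 to 0 °C; 30% H2O2 then aq NaOH, 0 °C
Reagents that add atoms: hydrogen peroxide, OO (oxygen of the new hydroxyl); trimethyl borate, COB(OC)OC, and (trimethylsilyl)methylmagnesium chloride, C[Si](C)(C)C[Mg]Cl, supply atoms only to the intermediates 7, 9 and 10
Why: Proposed new method: Me3SiCH2MgCl first deprotonates 6 to aryloxide 7 and then, at −78 °C, exchanges only the C–I bond of 3 (aryl C–Br bonds do not react with this sluggish Grignard reagent), whereupon the ortho-magnesiated triflate loses triflate at once and aryne 8 is born in the presence of excess 7. The bromine next to the triple bond distorts 8 so that the aryne carbon remote from it (C6) is the more electrophilic one, and the bulk of the doubly ortho-substituted aryloxide points the same way, so the O–C6 bond forms and magnesium ends up on C1 (9), where the adjacent C–Br bond stabilises the carbanion inductively. Since the whole sequence stays at −78 °C, 9 should not expel MgBrCl to give a second aryne before B(OMe)3 converts it into boronate 10, and hydroperoxide then induces the 1,2-shift of the aryl group from boron to oxygen that forms the C1–O bond at the ipso carbon. The closest known reaction types are aryne generation from 2-iodoaryl sulfonates by iodine–magnesium exchange, addition of magnesium thiolates and amides to such arynes with electrophilic trapping of the aryl Grignard formed, and borylation–oxidation of aryl Grignard reagents. New here are a magnesium aryloxide as the aryne nucleophile and the boron-to-oxygen exchange as the terminating event of a three-component coupling. No ring is closed and no stereocentre is formed. The step needs regioselective addition to the unsymmetrical aryne (secured by the C2 bromine), iodine-over-bromine selectivity in the exchange (secured by reagent and temperature) and an exchange reagent that is a poor nucleophile toward arynes so that 8 is left to the aryloxide; the acetal survives because the medium is never acidic.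

Step 6
Reactants: 11 2,4-dibromo-6-[3,4,6-tribromo-2-(1,3-dioxolan-2-yl)phenoxy]phenol
Product: 12 2-[2,3,5-tribromo-6-(3,5-dibromo-2-methoxyphenoxy)phenyl]-1,3-dioxolane
Conditions: MeI, K2CO3, DMF, rt
Reagents that add atoms: iodomethane, CI
Why: Williamson O-methylation of the only free hydroxyl; the acidic dibromophenol is fully ionised by K2CO3, methyl iodide is small enough for the flanked oxygen, and the acetal is inert to base.

Step 7
Reactants: 12 2-[2,3,5-tribromo-6-(3,5-dibromo-2-methoxyphenoxy)phenyl]-1,3-dioxolane
Product: 13 2,3,5-tribromo-6-(3,5-dibromo-2-methoxyphenoxy)benzaldehyde
Conditions: 2 M aq HCl, THF, 40 °C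
Reagents that add atoms: water, O
Why: Acid-catalysed acetal hydrolysis; the aryl ethers and aryl bromides are inert to dilute aqueous acid.

Step 8
Reactants: 13 2,3,5-tribromo-6-(3,5-dibromo-2-methoxyphenoxy)benzaldehyde
Product: 15 2,3,5-tribromo-6-(3,5-dibromo-2-methoxyphenoxy)phenol, via aryl formate 14 (not isolated)
Conditions: mCPBA, CH2Cl2, 40 °C; then MeOH, HCl (cat.), rt
Reagents that add atoms: 3-chloroperoxybenzoic acid, O=C(OO)c1cccc(Cl)c1
Why: Baeyer–Villiger oxidation of an aryl aldehyde: the peracid adds to the carbonyl and the aryl group, helped by the lone pair of the ortho aryloxy oxygen, migrates to oxygen to give formate 14. Acid-catalysed transesterification with methanol then frees the phenol; aryl bromides, the methyl ether and the diaryl ether are inert to the peracid.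

## Compound list

1 | 2,4-dibromophenol | Oc1ccc(Br)cc1Br | starting material
2 | 2,4-dibromo-6-iodophenol | Oc1c(I)cc(Br)cc1Br | intermediate
3 | 2,4-dibromo-6-iodophenyl trifluoromethanesulfonate | O=S(=O)(Oc1c(I)cc(Br)cc1Br)C(F)(F)F | intermediate
4 | 2-bromo-6-hydroxybenzaldehyde | O=Cc1c(O)cccc1Br | starting material
5 | 2,3,5-tribromo-6-hydroxybenzaldehyde | O=Cc1c(O)c(Br)cc(Br)c1Br | intermediate
6 | 3,4,6-tribromo-2-(1,3-dioxolan-2-yl)phenol | Oc1c(Br)cc(Br)c(Br)c1C1OCCO1 | intermediate
7 | chloromagnesium 3,4,6-tribromo-2-(1,3-dioxolan-2-yl)phenoxide | Cl[Mg]Oc1c(Br)cc(Br)c(Br)c1C1OCCO1 | intermediate (not isolated)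
8 | 3,5-dibromobenzyne (3,5-dibromo-1,2-didehydrobenzene) | BrC1=CC(Br)=CC#C1 | intermediate (not isolated)
9 | chloro{2,4-dibromo-6-[3,4,6-tribromo-2-(1,3-dioxolan-2-yl)phenoxy]phenyl}magnesium | Cl[Mg]c1c(Br)cc(Br)cc1Oc1c(Br)cc(Br)c(Br)c1C1OCCO1 | intermediate (not isolated)
10 | dimethyl {2,4-dibromo-6-[3,4,6-tribromo-2-(1,3-dioxolan-2-yl)phenoxy]phenyl}boronate | COB(OC)c1c(Br)cc(Br)cc1Oc1c(Br)cc(Br)c(Br)c1C1OCCO1 | intermediate (not isolated)
11 | 2,4-dibromo-6-[3,4,6-tribromo-2-(1,3-dioxolan-2-yl)phenoxy]phenol | Oc1c(Br)cc(Br)cc1Oc1c(Br)cc(Br)c(Br)c1C1OCCO1 | intermediate
12 | 2-[2,3,5-tribromo-6-(3,5-dibromo-2-methoxyphenoxy)phenyl]-1,3-dioxolane | COc1c(Br)cc(Br)cc1Oc1c(Br)cc(Br)c(Br)c1C1OCCO1 | intermediate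
13 | 2,3,5-tribromo-6-(3,5-dibromo-2-methoxyphenoxy)benzaldehyde | COc1c(Br)cc(Br)cc1Oc1c(Br)cc(Br)c(Br)c1C=O | intermediate
14 | 2,3,5-tribromo-6-(3,5-dibromo-2-methoxyphenoxy)phenyl formate | COc1c(Br)cc(Br)cc1Oc1c(Br)cc(Br)c(Br)c1OC=O | intermediate (not isolated)
15 | 2,3,5-tribromo-6-(3,5-dibromo-2-methoxyphenoxy)phenol | COc1c(Br)cc(Br)cc1Oc1c(Br)cc(Br)c(Br)c1O | target

## Step count and least certain steps

Total step count: 8. Longest linear sequence: 6 steps (steps 1, 2, 5, 6, 7, 8; the branch through steps 3, 4, 5, 6, 7, 8 is equally long).

**Step 5 (key step, proposed new method).**
- Most likely failure: slow addition of the hindered, electron-poor magnesium aryloxide to the aryne. The aryne would then be consumed by other pathways: attack by the exchange reagent or by the aryl Grignard already formed, or oligomerisation.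
- Further risks are erosion of regioselectivity, because the remote C4 bromine exerts a weak bias opposite to that of the C2 bromine; premature loss of MgBrCl from the ortho-bromo aryl Grignard if the temperature rises; and protodeboronation of the doubly flanked boronate competing with its oxidation.
- Fallback (known chemistry), setting out from 2 and 6 and returning at 12, so that step 6 is no longer needed:
  - O-methylation of 2 (MeI, K2CO3, DMF) would give 1,5-dibromo-3-iodo-2-methoxybenzene F1.
  - Oxidation of F1 to the trivalent iodine stage with mCPBA and TsOH·H2O in MeCN, followed by 1,3,5-trimethoxybenzene, would give (3,5-dibromo-2-methoxyphenyl)(2,4,6-trimethoxyphenyl)iodonium 4-methylbenzenesulfonate F2.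
  - Metal-free O-arylation of 6 with F2 (K2CO3, MeCN, 60 °C) should transfer the ortho-substituted, electron-poor aryl group and leave the trimethoxyphenyl group on iodine, giving 12. Ligand coupling at iodine tolerates hindered phenoxides and aryl bromides.

**Step 8.**
- Most likely failure: hydride instead of aryl migration in the peracid adduct, which would oxidise the aldehyde to the carboxylic acid, because three bromines lower the migratory aptitude of the ring. Slow addition of the peracid to the flanked carbonyl is a second risk.
- Fallback, setting out from 13 and returning at 15:
  - Addition of MeMgBr (THF, −78 °C; no bromine–magnesium exchange with this reagent) would give racemic 1-[2,3,5-tribromo-6-(3,5-dibromo-2-methoxyphenoxy)phenyl]ethan-1-ol F3.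
  - Dess–Martin oxidation would give 1-[2,3,5-tribromo-6-(3,5-dibromo-2-methoxyphenoxy)phenyl]ethan-1-one F4.
  - Baeyer–Villiger oxidation of this twisted aryl methyl ketone with CF3CO3H (Na2HPO4, CH2Cl2) should proceed by aryl migration, since methyl migrates poorly and no hydride is available, to give 2,3,5-tribromo-6-(3,5-dibromo-2-methoxyphenoxy)phenyl acetate F5.
  - Methanolysis of F5 (K2CO3, MeOH) gives 15.

**Step 4.**
- Most likely failure: incomplete acetalization and reversion during isolation, because the intramolecular hydrogen bond of the salicylaldehyde lowers carbonyl reactivity and the neighbouring phenol assists hydrolysis of the product.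
- Fallback, setting out from 5 and returning at 13, with the aldehyde carried as an alkene instead of an acetal:
  - Wittig methylenation of 5 (Ph3PCH3Br, KOtBu 2.2 equiv, THF) would give 3,4,6-tribromo-2-ethenylphenol F6.
  - The coupling of step 5 applied to F6 and 3 would give 2,4-dibromo-6-(3,4,6-tribromo-2-ethenylphenoxy)phenol F7.
  - Methylation as in step 6 would give 1,5-dibromo-2-methoxy-3-(3,4,6-tribromo-2-ethenylphenoxy)benzene F8.
  - Ozonolysis of F8 (O3, CH2Cl2/MeOH, −78 °C; Me2S) gives 13, which makes step 7 unnecessary.

## Further compounds

F1 | step 5 | 1,5-dibromo-3-iodo-2-methoxybenzene | COc1c(Br)cc(Br)cc1I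
F2 | step 5 | (3,5-dibromo-2-methoxyphenyl)(2,4,6-trimethoxyphenyl)iodonium 4-methylbenzenesulfonate | COc1cc(OC)c([I+]c2cc(Br)cc(Br)c2OC)c(OC)c1.Cc1ccc(S(=O)(=O)[O-])cc1
F3 | step 8 | racemic 1-[2,3,5-tribromo-6-(3,5-dibromo-2-methoxyphenoxy)phenyl]ethan-1-ol | COc1c(Br)cc(Br)cc1Oc1c(Br)cc(Br)c(Br)c1C(C)O
F4 | step 8 | 1-[2,3,5-tribromo-6-(3,5-dibromo-2-methoxyphenoxy)phenyl]ethan-1-one | COc1c(Br)cc(Br)cc1Oc1c(Br)cc(Br)c(Br)c1C(C)=O
F5 | step 8 | 2,3,5-tribromo-6-(3,5-dibromo-2-methoxyphenoxy)phenyl acetate | COc1c(Br)cc(Br)cc1Oc1c(Br)cc(Br)c(Br)c1OC(C)=O
F6 | step 4 | 3,4,6-tribromo-2-ethenylphenol | C=Cc1c(O)c(Br)cc(Br)c1Br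
F7 | step 4 | 2,4-dibromo-6-(3,4,6-tribromo-2-ethenylphenoxy)phenol | Oc1c(Br)cc(Br)cc1Oc1c(Br)cc(Br)c(Br)c1C=C
F8 | step 4 | 1,5-dibromo-2-methoxy-3-(3,4,6-tribromo-2-ethenylphenoxy)benzene | COc1c(Br)cc(Br)cc1Oc1c(Br)cc(Br)c(Br)c1C=C
A1 | alternative 1 | 1-(3,5-dibromo-2-methoxyphenoxy)propan-2-one | COc1c(Br)cc(Br)cc1OCC(C)=O
A2 | alternative 1 | sodium nitromalonaldehyde (sodium 2-nitro-1,3-dioxopropan-2-ide) | [Na+].O=C[C-](C=O)[N+](=O)[O-]
A3 | alternative 1 | 2-(3,5-dibromo-2-methoxyphenoxy)-4-nitrophenol | COc1c(Br)cc(Br)cc1Oc1cc([N+](=O)[O-])ccc1O
A4 | alternative 2 | 1-[3,4,6-tribromo-2-(1,3-dioxolan-2-yl)phenoxy]propan-2-one | CC(=O)COc1c(Br)cc(Br)c(Br)c1C1OCCO1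
A5 | alternative 2 | bromomalonaldehyde (2-bromopropanedial) | O=CC(Br)C=O
A6 | alternative 2 | 4-bromo-2-[3,4,6-tribromo-2-(1,3-dioxolan-2-yl)phenoxy]phenol | Oc1ccc(Br)cc1Oc1c(Br)cc(Br)c(Br)c1C1OCCO1
A7 | alternative 3 | racemic 2-chlorocyclohexan-1-one | O=C1CCCCC1Cl
A8 | alternative 3 | racemic 2,3,5-tribromo-6-[(2-oxocyclohexyl)oxy]benzaldehyde | O=Cc1c(OC2CCCCC2=O)c(Br)cc(Br)c1Br
A9 | alternative 3 | 3,5,6-tribromo-2-(3,5-dibromo-2-hydroxyphenoxy)benzaldehyde | O=Cc1c(Oc2cc(Br)cc(Br)c2O)c(Br)cc(Br)c1Br
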